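**Strategy.** Everything rests on seeing C4–C5 of the 1,2-dioxane (the methyl-bearing ring-fusion carbon and its CH2 neighbour) as a two-carbon unit slipped between C3 and C6, the two carbons that carry the O–O bridge. Dichloroketene adds across a geometrically pure trisubstituted alkene (C3=C6), making C3–C4 and C5–C6 in one operation as a cyclobutanone. Its cis geometry is relayed by a torquoselective 4π ring opening into an (E,E)-diene, whose termini C3 and C6 then take up singlet oxygen suprafacially. Bromolactonisation closes the γ-lactone onto C4 and resolves the racemate. The precursor of the key step is an acyclic β,γ-unsaturated ester.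

Key step: step 6

Atom labels used: C1 lactone C=O, C2 lactone CH2, C3 the CH–O–O carbon, C4 the ring-fusion C(CH3)–O(lactone), C5 the dioxane CH2, C6 the C(CH3)(aryldecyl)–O–O carbon.

Assumption: the sense of the kinetic resolution in step 13 cannot be predicted with certainty. (DHQD)2PHAL is written; its pseudo-enantiomer (DHQ)2PHAL takes its place if that is the one that consumes the (3R,6S)-acid faster.

Step 1
Reactants: 1 4-bromophenol
Product: 2 (4-bromophenoxy)triisopropylsilane
Conditions: TIPSCl, imidazole, DMF, 25 °C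
Reagents that add atoms: triisopropylsilyl chloride, CC(C)[Si](Cl)(C(C)C)C(C)C
Why: Imidazole-assisted O-silylation of a phenol; the bulky aryl silyl ether should survive the organometallic, acidic and thermal steps and come off at the end with fluoride without touching the O–O bond.

Step 2
Reactants: 2 (4-bromophenoxy)triisopropylsilane; 3 1,10-dibromodecane
Product: 5 [4-(10-bromodecyl)phenoxy]triisopropylsilane, via aryl Grignard reagent 4 (not isolated)
Conditions: Mg, THF, 40 °C; then 3 (3 equiv), Li2CuCl4 (3 mol%), THF, 0 °C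
Reagents that add atoms: none
Why: Copper-catalysed Grignard–alkyl bromide cross-coupling (Kochi coupling); the excess of dibromide should hold back double arylation.

Step 3
Reactants: 5 [4-(10-bromodecyl)phenoxy]triisopropylsilane
Product: 6 [4-(dodec-11-yn-1-yl)phenoxy]triisopropylsilane
Conditions: LiC≡CH·H2NCH2CH2NH2, DMSO, 0 → 25 °C
Reagents that add atoms: lithium acetylide ethylenediamine complex, [Li]C#C.NCCN
Why: SN2 alkylation of acetylide by an unhindered primary bromide.

Step 4
Reactants: 6 [4-(dodec-11-yn-1-yl)phenoxy]triisopropylsilane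
Product: 8 {4-[(E)-12-iodo-11-methyldodec-11-en-1-yl]phenoxy}triisopropylsilane, via alkenylalane 7 (not isolated)
Conditions: AlMe3 (2 equiv), Cp2ZrCl2 (0.25 equiv), CH2Cl2, 0 → 25 °C; then I2, THF, −30 → 0 °C
Reagents that add atoms: trimethylaluminium, C[Al](C)C; iodine, II
Why: Negishi zirconium-catalysed carboalumination adds CH3 and Al syn with CH3 on the internal carbon, and iodinolysis with retention should give the (E)-iodide (chain trans to iodine), the source of the later C3=C6 geometry.

Step 5
Reactants: 8 {4-[(E)-12-iodo-11-methyldodec-11-en-1-yl]phenoxy}triisopropylsilane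
Product: 9 methyl (E)-4-methyl-14-[4-(triisopropylsilyloxy)phenyl]tetradec-3-enoate
Conditions: BrZnCH2CO2Me (from BrCH2CO2Me and Zn dust, THF), Pd(PPh3)4 (5 mol%), THF/DMPU, 60 °C
Reagents that add atoms: methyl bromoacetate, COC(=O)CBr
Why: Palladium-catalysed cross-coupling of a Reformatsky reagent with an alkenyl iodide (Negishi-type) proceeds with retention of alkene geometry, and the weakly basic zinc enolate should not pull the double bond into conjugation.

Step 6
Reactants: 9 methyl (E)-4-methyl-14-[4-(triisopropylsilyloxy)phenyl]tetradec-3-enoate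
Product: 10 methyl 2-[3,3-dichloro-2-methyl-4-oxo-2-{10-[4-(triisopropylsilyloxy)phenyl]decyl}cyclobutyl]acetate (racemic; CH2CO2Me cis to the ring methyl)
Conditions: Cl3CCOCl (2 equiv, slow addition), Zn–Cu couple, POCl3, Et2O, 35 °C
Reagents that add atoms: trichloroacetyl chloride, ClC(Cl)(Cl)C(Cl)=O
Why: Dichloroketene, made in the flask by zinc dechlorination of trichloroacetyl chloride, adds to the electron-rich trisubstituted alkene in a concerted but asynchronous [π2s+π2a] process, the thermal ketene–alkene [2+2] cycloaddition. The four-membered ring is closed by cycloaddition: the ketene carbonyl carbon (future C4) bonds to the CH terminus C3 and the CCl2 carbon (future C5) to the fully substituted C6. This regiochemistry follows from the transition state, in which bonding to the electrophilic carbonyl carbon leads and positive charge builds on the carbon best able to carry it, the tertiary C6. Both new stereocentres (C3 and C6) arise together and their relative configuration is fixed by suprafacial addition to the (E)-alkene; the product is racemic, which is harmless because these centres are later erased into diene geometry and rewritten. Chemoselectivity rests on the alkene being the only nucleophilic π bond (ester, aryl silyl ether and chain are inert) and on POCl3 binding the ZnCl2 that would otherwise promote ketene polymerisation, double-bond migration or enolisation towards C3.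

Step 7
Reactants: 10 the dichlorocyclobutanone
Product: 11 methyl 2-[2-methyl-4-oxo-2-{10-[4-(triisopropylsilyloxy)phenyl]decyl}cyclobutyl]acetate (racemic; cis as in 10)
Conditions: Zn dust, AcOH, 25 °C
Reagents that add atoms: none
Why: Reductive dechlorination of an α,α-dichloroketone through zinc enolates at C5; the weak acid and short contact should leave the C3–H next to the carbonyl unepimerised.

Step 8
Reactants: 11 the cyclobutanone
Product: 13 methyl 2-[4-methyl-4-{10-[4-(triisopropylsilyloxy)phenyl]decyl}-2-(trifluoromethanesulfonyloxy)cyclobut-2-en-1-yl]acetate (racemic; CH2CO2Me cis to the C4 methyl), via potassium enolate 12 (not isolated)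
Conditions: KN(SiMe3)2 (1.05 equiv), THF, −78 °C; then PhNTf2, −78 → 0 °C
Reagents that add atoms: N-phenylbis(trifluoromethanesulfonimide), O=S(=O)(N(c1ccccc1)S(=O)(=O)C(F)(F)F)C(F)(F)F
Why: Kinetic deprotonation by a bulky amide should take the ketone α-CH2 (C5) rather than the hindered methine C3 or the less acidic ester CH2, and O-triflation of the enolate locks the C4=C5 double bond while C3 keeps its configuration.

Step 9
Reactants: 13 the cyclobutenyl triflate
Product: 14 methyl 2-[2,4-dimethyl-4-{10-[4-(triisopropylsilyloxy)phenyl]decyl}cyclobut-2-en-1-yl]acetate (racemic; CH2CO2Me cis to the C4 methyl)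
Conditions: MeZnCl (2 equiv), Pd(PPh3)4 (5 mol%), THF, 25 → 50 °C
Reagents that add atoms: methylzinc chloride, C[Zn]Cl
Why: Negishi cross-coupling of an alkenyl triflate installs the C4 methyl group; the ester tolerates the organozinc.

Step 10
Reactants: 14 the 1-methylcyclobutene
Product: 15 methyl (3E,5E)-4,6-dimethyl-16-[4-(triisopropylsilyloxy)phenyl]hexadeca-3,5-dienoate
Conditions: mesitylene (0.05 M), BHT (cat.), 165 °C, Ar
Reagents that add atoms: none
Why: Thermal conrotatory 4π electrocyclic ring opening breaks C3–C6. Torquoselectivity turns the CH2CO2Me arm on C3 outward, so conrotation turns the trans-disposed decyl chain on C6 outward and the methyl inward; the other mode would force two alkyl groups inward. The two bonds made in step 6 thus become the (3E,5E)-diene.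

Step 11
Reactants: 15 the diene ester
Product: 16 (3E,5E)-4,6-dimethyl-16-[4-(triisopropylsilyloxy)phenyl]hexadeca-3,5-dienoic acid
Conditions: Me3SnOH (5 equiv), ClCH2CH2Cl, 70 °C; 5% aq HCl work-up
Reagents that add atoms: trimethyltin hydroxide, C[Sn](C)(C)O
Why: Mild tin hydroxide ester cleavage avoids the α-deprotonation that would move the diene into conjugation and spares the aryl silyl ether.

Step 12
Reactants: 16 the diene acid
Product: 17 2-[(3R*,6S*)-4,6-dimethyl-6-{10-[4-(triisopropylsilyloxy)phenyl]decyl}-3,6-dihydro-1,2-dioxin-3-yl]acetic acid (racemic; H on C3 cis to CH3 on C6)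
Conditions: O2, 5,10,15,20-tetraphenylporphyrin (1 mol%), CH2Cl2, visible light, −20 °C
Reagents that add atoms: dioxygen, O=O
Why: Singlet-oxygen [4+2] cycloaddition to the s-cis diene is suprafacial, so the two inside groups (H on C3, CH3 on C6) end up cis and the two outside groups (CH2CO2H, chain) cis; this sets the relative configuration of C3 and C6 as in the target.

Step 13
Reactants: 17 the racemic dioxine acid
Product: 18 (3S,4R,4aS,7aR)-4-bromo-3,4a-dimethyl-3-{10-[4-(triisopropylsilyloxy)phenyl]decyl}tetrahydrofuro[3,2-c][1,2]dioxin-6(3H)-one (Br trans to the lactone oxygen); the (3S,6R)-acid is left behind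
Conditions: NBS (0.55 equiv), (DHQD)2PHAL (10 mol%), PhCO2H (20 mol%), CHCl3/hexane 1:1, −40 °C; unreacted acid removed by extraction into cold aq NaHCO3
Reagents that add atoms: N-bromosuccinimide, O=C1CCC(=O)N1Br
Why: Catalytic asymmetric 5-exo bromolactonisation run as a kinetic resolution. The carboxylate can only close a cis-fused γ-lactone on C4 from the face that carries the CH2CO2H arm, anti to the bromonium on C5, so the two enantiomers of 17 must use opposite alkene faces. The cinchona-bound bromine donor should then react faster with the (3R,6S)-acid, fixing C4 (lactone O cis to C2, CH3 cis to the C6 methyl) and the temporary C–Br centre.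

Step 14
Reactants: 18 the bromolactone
Product: 19 (3S,4aR,7aR)-3,4a-dimethyl-3-{10-[4-(triisopropylsilyloxy)phenyl]decyl}tetrahydrofuro[3,2-c][1,2]dioxin-6(3H)-one (O-TIPS plakortolide S)
Conditions: Bu3SnH (1.5 equiv), AIBN (0.1 equiv), benzene, 75 °C
Reagents that add atoms: none
Why: Radical-chain tin hydride reduction of the secondary C–Br bond; bromine abstraction and hydrogen transfer at high tin hydride concentration should outrun attack on the neighbouring O–O bond, and C5 becomes CH2 with no stereocentre affected.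

Step 15
Reactants: 19 O-TIPS plakortolide S
Product: 20 plakortolide S, (3S,4aR,7aR)-3-[10-(4-hydroxyphenyl)decyl]-3,4a-dimethyltetrahydrofuro[3,2-c][1,2]dioxin-6(3H)-one
Conditions: HF·pyridine, THF/pyridine, 0 → 25 °C
Reagents that add atoms: none
Why: Fluoride-driven cleavage of the aryl silyl ether under buffered, non-basic conditions should leave the lactone and the base-sensitive dialkyl peroxide untouched.

**Compound list**

1 | 4-bromophenol | Oc1ccc(Br)cc1 | starting material
2 | (4-bromophenoxy)triisopropylsilane | CC(C)[Si](Oc1ccc(Br)cc1)(C(C)C)C(C)C | intermediate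
3 | 1,10-dibromodecane | BrCCCCCCCCCCBr | starting material
4 | [4-(triisopropylsilyloxy)phenyl]magnesium bromide (not isolated) | CC(C)[Si](Oc1ccc([Mg]Br)cc1)(C(C)C)C(C)C | intermediate
5 | [4-(10-bromodecyl)phenoxy]triisopropylsilane | BrCCCCCCCCCCc1ccc(O[Si](C(C)C)(C(C)C)C(C)C)cc1 | intermediate
6 | [4-(dodec-11-yn-1-yl)phenoxy]triisopropylsilane | C#CCCCCCCCCCCc1ccc(O[Si](C(C)C)(C(C)C)C(C)C)cc1 | intermediate
7 | dimethyl[(E)-2-methyl-12-{4-(triisopropylsilyloxy)phenyl}dodec-1-en-1-yl]alane (not isolated) | C[Al](C)/C=C(\C)CCCCCCCCCCc1ccc(O[Si](C(C)C)(C(C)C)C(C)C)cc1 | intermediate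
8 | {4-[(E)-12-iodo-11-methyldodec-11-en-1-yl]phenoxy}triisopropylsilane | I/C=C(\C)CCCCCCCCCCc1ccc(O[Si](C(C)C)(C(C)C)C(C)C)cc1 | intermediate
9 | methyl (E)-4-methyl-14-[4-(triisopropylsilyloxy)phenyl]tetradec-3-enoate | COC(=O)C/C=C(\C)CCCCCCCCCCc1ccc(O[Si](C(C)C)(C(C)C)C(C)C)cc1 | intermediate
10 | methyl 2-[3,3-dichloro-2-methyl-4-oxo-2-{10-[4-(triisopropylsilyloxy)phenyl]decyl}cyclobutyl]acetate, racemic, CH2CO2Me cis to ring methyl (one enantiomer drawn) | O=C1C(Cl)(Cl)[C@@](C)(CCCCCCCCCCc2ccc(O[Si](C(C)C)(C(C)C)C(C)C)cc2)[C@@H]1CC(=O)OC | intermediate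
11 | methyl 2-[2-methyl-4-oxo-2-{10-[4-(triisopropylsilyloxy)phenyl]decyl}cyclobutyl]acetate, racemic, cis (one enantiomer drawn) | O=C1C[C@@](C)(CCCCCCCCCCc2ccc(O[Si](C(C)C)(C(C)C)C(C)C)cc2)[C@@H]1CC(=O)OC | intermediate
12 | potassium cyclobutenolate of 11, enolised towards the ring CH2 (not isolated) | [K+].[O-]C1=C[C@@](C)(CCCCCCCCCCc2ccc(O[Si](C(C)C)(C(C)C)C(C)C)cc2)[C@@H]1CC(=O)OC | intermediate
13 | methyl 2-[4-methyl-4-{10-[4-(triisopropylsilyloxy)phenyl]decyl}-2-(trifluoromethanesulfonyloxy)cyclobut-2-en-1-yl]acetate, racemic, cis | O=S(=O)(OC1=C[C@@](C)(CCCCCCCCCCc2ccc(O[Si](C(C)C)(C(C)C)C(C)C)cc2)[C@@H]1CC(=O)OC)C(F)(F)F | intermediate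
14 | methyl 2-[2,4-dimethyl-4-{10-[4-(triisopropylsilyloxy)phenyl]decyl}cyclobut-2-en-1-yl]acetate, racemic, cis | CC1=C[C@@](C)(CCCCCCCCCCc2ccc(O[Si](C(C)C)(C(C)C)C(C)C)cc2)[C@@H]1CC(=O)OC | intermediate
15 | methyl (3E,5E)-4,6-dimethyl-16-[4-(triisopropylsilyloxy)phenyl]hexadeca-3,5-dienoate | COC(=O)C/C=C(\C)/C=C(\C)CCCCCCCCCCc1ccc(O[Si](C(C)C)(C(C)C)C(C)C)cc1 | intermediate
16 | (3E,5E)-4,6-dimethyl-16-[4-(triisopropylsilyloxy)phenyl]hexadeca-3,5-dienoic acid | OC(=O)C/C=C(\C)/C=C(\C)CCCCCCCCCCc1ccc(O[Si](C(C)C)(C(C)C)C(C)C)cc1 | intermediate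
17 | 2-[(3R*,6S*)-4,6-dimethyl-6-{10-[4-(triisopropylsilyloxy)phenyl]decyl}-3,6-dihydro-1,2-dioxin-3-yl]acetic acid, racemic (the (3R,6S) enantiomer drawn) | C[C@]1(CCCCCCCCCCc2ccc(O[Si](C(C)C)(C(C)C)C(C)C)cc2)C=C(C)[C@@H](CC(O)=O)OO1 | intermediate
18 | (3S,4R,4aS,7aR)-4-bromo-3,4a-dimethyl-3-{10-[4-(triisopropylsilyloxy)phenyl]decyl}tetrahydrofuro[3,2-c][1,2]dioxin-6(3H)-one | C[C@]1(CCCCCCCCCCc2ccc(O[Si](C(C)C)(C(C)C)C(C)C)cc2)[C@H](Br)[C@@]2(C)OC(=O)C[C@H]2OO1 | intermediate
19 | (3S,4aR,7aR)-3,4a-dimethyl-3-{10-[4-(triisopropylsilyloxy)phenyl]decyl}tetrahydrofuro[3,2-c][1,2]dioxin-6(3H)-one | C[C@]1(CCCCCCCCCCc2ccc(O[Si](C(C)C)(C(C)C)C(C)C)cc2)C[C@@]2(C)OC(=O)C[C@H]2OO1 | intermediate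
20 | plakortolide S | C[C@]1(CCCCCCCCCCc2ccc(O)cc2)C[C@@]2(C)OC(=O)C[C@H]2OO1 | target

**Step count and risks**

Total steps: 15. Longest linear sequence: 15 (from 4-bromophenol).

Steps most likely to fail:

Step 13. The catalyst may not tell the two enantiomers of 17 apart well enough, so both cyclise and 18 is formed with low enantiomeric purity. Fallback: from 17, uncatalysed iodolactonisation (I2, NaHCO3, MeCN, 0 °C) gives the racemic iodolactone, rac-(3S,4R,4aS,7aR)-4-iodo-3,4a-dimethyl-3-{10-[4-(triisopropylsilyloxy)phenyl]decyl}tetrahydrofuro[3,2-c][1,2]dioxin-6(3H)-one F1. Its enantiomers are separated by preparative HPLC on a chiral stationary phase (amylose tris(3,5-dimethylphenylcarbamate)), and Bu3SnH/AIBN deiodination of the (3S,4R,4aS,7aR) enantiomer comes back to the route at 19.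

Step 12. The ene reaction of singlet oxygen at the allylic methyl and methylene hydrogens may outrun the [4+2] addition, because the s-cis conformer with an inside methyl is thinly populated; a stepwise perepoxide path may also erode suprafaciality. Fallback: from 15, ground-state oxygen is added through the diene radical cation ((4-BrC6H4)3N·SbCl6, 5 mol%, O2, CH2Cl2, −78 °C), a chain process with no ene channel. This gives the racemic dioxine ester, methyl 2-[(3R*,6S*)-4,6-dimethyl-6-{10-[4-(triisopropylsilyloxy)phenyl]decyl}-3,6-dihydro-1,2-dioxin-3-yl]acetate F2; Me3SnOH cleavage of the ester comes back at 17.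

Step 6. The cycloaddition to the hindered, inductively deactivated alkene may be slow, so that dichloroketene oligomerises; zinc halide may also enolise the α,α-dichloroketone towards C3 and scramble the cis relationship. Fallback: from 9, the cationic keteniminium [2+2] (N,N-dimethylacetamide, Tf2O, 2,4,6-collidine, ClCH2CH2Cl, 80 °C) forms the same two C–C bonds with the same regiochemistry and suprafaciality and no zinc halide. It gives the cyclobutaniminium salt, N-[2-(2-methoxy-2-oxoethyl)-3-methyl-3-{10-[4-(triisopropylsilyloxy)phenyl]decyl}cyclobutylidene]-N-methylmethanaminium triflate F3; hydrolysis with aqueous NaHCO3 comes back at 11, with no dechlorination step.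

**Further compounds**

F1 | step 13 | rac-(3S,4R,4aS,7aR)-4-iodo-3,4a-dimethyl-3-{10-[4-(triisopropylsilyloxy)phenyl]decyl}tetrahydrofuro[3,2-c][1,2]dioxin-6(3H)-one | C[C@]1(CCCCCCCCCCc2ccc(O[Si](C(C)C)(C(C)C)C(C)C)cc2)[C@H](I)[C@@]2(C)OC(=O)C[C@H]2OO1
F2 | step 12 | methyl 2-[(3R*,6S*)-4,6-dimethyl-6-{10-[4-(triisopropylsilyloxy)phenyl]decyl}-3,6-dihydro-1,2-dioxin-3-yl]acetate (racemic) | C[C@]1(CCCCCCCCCCc2ccc(O[Si](C(C)C)(C(C)C)C(C)C)cc2)C=C(C)[C@@H](CC(=O)OC)OO1
F3 | step 6 | N-[2-(2-methoxy-2-oxoethyl)-3-methyl-3-{10-[4-(triisopropylsilyloxy)phenyl]decyl}cyclobutylidene]-N-methylmethanaminium trifluoromethanesulfonate (racemic, cis) | C[N+](C)=C1C[C@@](C)(CCCCCCCCCCc2ccc(O[Si](C(C)C)(C(C)C)C(C)C)cc2)[C@@H]1CC(=O)OC.[O-]S(=O)(=O)C(F)(F)F
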